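(The readings come from a simulation with constants of no real substance; noise was put on by code.)

I began with the easy step: the average divides monomer in chains by chains begun, and although the runs do not show the number of chains, the initiator supply can be estimated.

common to all: pre-initiator 8 mol%; impurity 13 mM
- violet: free monomer 0.40 M; transfer agent 0.024 M; run made earlier
- teal: free monomer 0.60 M; transfer agent 0.024 M; run made earlier
- grey: free monomer 0.80 M; transfer agent 0.048 M; run made earlier
- epsilon: free monomer 0.80 M; transfer agent 0.0240 M; time 8.0 h
- delta: free monomer 0.80 M; transfer agent 0.0240 M; time 2.5 h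

| run | time / h | monomer in chains / % | free monomer / % |
|---|---|---|---|
| violet | 0.833 | 0.1 | 100.5 |
| violet | 1.33 | 0.5 | 100.0 |
| violet | 2.50 | 0 | 100.4 |
| violet | 5.00 | 2.1 | 99.4 |
| violet | 10.0 | 15.1 | 84.9 |
| teal | 0.833 | 0 | 100.2 |
| teal | 1.33 | 0.2 | 99.4 |
| teal | 2.50 | 0.5 | 99.5 |
| teal | 5.00 | 9.6 | 89.8 |
| teal | 10.0 | 35.7 | 63.8 |
| grey | 2.00 | 0.1 | 99.4 |
| grey | 4.00 | 8.4 | 91.7 |
| grey | 6.00 | 15.8 | 82.9 |
| grey | 8.00 | 24.7 | 75.8 |
| grey | 10.0 | 31.2 | 69.2 |

(standard deviation of a reading: 0.5 percentage points)

1. which of the two ends with the longer chains by the average number of monomer units in a chain (chains begun, living or dead) ("neither" if they lie within 10%) (epsilon / delta / neither)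
2. average number of monomer units in a chain (chains begun, living or dead) at the end, epsilon
3. average number of monomer units in a chain (chains begun, living or dead) at the end, delta

- the average divides the monomer in chains by the number of chains begun, living and dead together
- candidate steps: free monomer + initiator -> living end + monomer in chains; free monomer + living end -> monomer in chains + living end; living end + transfer agent -> dead chain; pre-initiator -> initiator; initiator + impurity -> spent initiator
- the earlier runs do not show the number of chains; that part of a forecast is a guess

Grey's readings from 4.00 h to 10.0 h ran straight, and drawn back they met zero at 1.79 h. I took this induction period as the time in which c(pre-initiator) released as much initiator as c(impurity), which gave a first-order release constant of 0.127 h⁻¹. For epsilon at 8.0 h that left 27.8 mM as the chain budget, initiator released minus impurity charged, and for delta at 2.5 h it left 4.40 mM.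

I counted each budgeted initiator as a chain. Grey held 24.7% in chains at 8.00 h with twice epsilon's transfer agent, which gave me a lower limit of 7.11 for epsilon. Doubling that amount in chains gave me an upper limit of 14.2. Teal has epsilon's transfer agent but less free monomer and so less pre-initiator. Read at the same age past its own lag, 8.70 h, it raised the lower limit to 8.32. For delta, grey interpolated to 2.5 h gave 3.96, and doubling gave 7.91.

The forecast said epsilon, with 15 for epsilon and 3 for delta, calling the latter “very sensitive to lag”. Its epsilon value stood above my upper limit, and its delta value below my lower one.

The flask gave epsilon, with 13.2 for epsilon and 5.38 for delta, inside both brackets.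

    free monomer + initiator → living end + monomer in chains (k = 0.00260 L mol⁻¹ s⁻¹)
    free monomer + living end → monomer in chains + living end, rate k2*[living end]*[free monomer] (k = 0.00500 L mol⁻¹ s⁻¹)
    living end + transfer agent → dead chain (kL = 0.0150 L mol⁻¹ s⁻¹)
    pre-initiator → initiator (k = 3.50 × 10⁻⁵ s⁻¹)
    initiator + impurity → spent initiator (k = 6.50 L mol⁻¹ s⁻¹)

Epsilon's 44.4% of the charge in chains, over the budget of 27.8 mM, gives 12.8, with 26.9 mM of chains actually begun. The gap between the flasks is mainly the difference in time: with that difference taken away, delta run to 8.0 h gives 13.2. In the neighbour with 4.8 mol% pre-initiator, the budget falls to 11.5 mM, and its 15.6% in chains gives 10.9; the computed average there is 11.2.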